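**Strategy.** The flavone is cut across ring C at C4–C4a and O1–C2. This splits it into an intact ring A triol and an aroyl(methoxy)acetate that already carries C2, C3–OMe, C4 and ring B. Ring A is locally symmetric about the C4a···C7 axis (C5–OH/C8a–O and C6–OMe/C8–OMe are pairwise equivalent). Hence 2,4-dimethoxybenzene-1,3,5-triol has one ring C–H and two identical flanking hydroxyls, and needs no protection. One thermal, acid-free condensation with ethyl 3-[4-(benzyloxy)-2,5-dimethoxyphenyl]-2-methoxy-3-oxopropanoate should C-acylate that carbon and close the pyranone, giving the complete 3-methoxyflavone. Only the 4'-benzyl ether then remains to be removed.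

Key step: step 8

Remarks on the chemistry: 1,3,5-tris(benzyloxy)benzene is taken as a purchasable starting material, because direct O-benzylation of phloroglucinol suffers from C-benzylation. Aldol 11 is carried as a mixture of racemic diastereomers, since both of its stereocentres are removed or made labile in step 7. Keto ester 12 is racemic and enolisable.

**Route**

Step 1
Reactants: 1 1,3,5-tris(benzyloxy)benzene
Product: 2 1,3,5-tris(benzyloxy)-2,4-dibromobenzene
Conditions: NBS (2.05 equiv), CH2Cl2, −10 °C to rt, dark
Reagents that add atoms: N-bromosuccinimide O=C1CCC(=O)N1Br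
Why: Electrophilic aromatic bromination of a phloroglucinol triether, in which every ring C–H is activated by three alkoxy groups and the third substitution is much slower than the first two, so two equivalents of NBS in the dark should stop at the 2,4-dibromide and leave the benzylic positions alone.

Step 2
Reactants: 2 1,3,5-tris(benzyloxy)-2,4-dibromobenzene
Product: 3 1,3,5-tris(benzyloxy)-2,4-dimethoxybenzene
Conditions: NaOMe (10 equiv), CuI (0.4 equiv), MeOH/DMF, 110 °C, Ar
Reagents that add atoms: sodium methoxide [Na+].[O-]C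
Why: Ullmann-type copper-catalysed methoxylation of aryl bromides tolerates ortho-alkoxy neighbours and does not affect benzyl ethers, so both bromines should be exchanged for methoxy groups.

Step 3
Reactants: 3 1,3,5-tris(benzyloxy)-2,4-dimethoxybenzene
Product: 4 2,4-dimethoxybenzene-1,3,5-triol
Conditions: H2 (1 atm), 10% Pd/C, EtOAc/MeOH, rt; filtered and concentrated under Ar
Reagents that add atoms: none
Why: Catalytic hydrogenolysis cleaves the three benzyl aryl ethers while aryl methyl ethers are inert; the electron-rich triol is kept under argon and used at once in step 8.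

Step 4
Reactants: 5 2,5-dimethoxyphenol
Product: 6 2-(benzyloxy)-1,4-dimethoxybenzene
Conditions: BnBr, K2CO3, DMF, rt
Reagents that add atoms: benzyl bromide BrCc1ccccc1
Why: Williamson O-alkylation of the phenoxide with a reactive benzylic bromide.

Step 5
Reactants: 6 2-(benzyloxy)-1,4-dimethoxybenzene
Product: 8 4-(benzyloxy)-2,5-dimethoxybenzaldehyde, via aryl iminium dichlorophosphate 7 (not isolated)
Conditions: POCl3 (1.5 equiv), DMF, 0 to 60 °C; then ice-water
Reagents that add atoms: N,N-dimethylformamide CN(C)C=O; water O
Why: Vilsmeier–Haack formylation of a 1,2,4-trialkoxybenzene takes place para to the benzyloxy group and ortho to a methoxy group (C5 of 6), the site at which 1,2,4-trimethoxybenzene is formylated, because C3 is flanked on both sides and C6 has only one ortho oxygen; hydrolysis of iminium salt 7 releases the aldehyde.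

Step 6
Reactants: 8 4-(benzyloxy)-2,5-dimethoxybenzaldehyde; 9 ethyl methoxyacetate
Product: 11 ethyl 3-[4-(benzyloxy)-2,5-dimethoxyphenyl]-3-hydroxy-2-methoxypropanoate, via lithium enolate of ethyl methoxyacetate 10 (not isolated)
Conditions: 9, LiN(iPr)2 (1.1 equiv), THF, −78 °C; then 8; aq NH4Cl
Reagents that add atoms: none
Why: Aldol addition of a preformed lithium ester enolate to a non-enolisable aromatic aldehyde at low temperature; the two new stereocentres (C2 and C3) form without control as racemic syn and anti isomers, which does not matter because C3 is oxidised and C2 becomes enolisable in step 7.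

Step 7
Reactants: 11 ethyl 3-[4-(benzyloxy)-2,5-dimethoxyphenyl]-3-hydroxy-2-methoxypropanoate
Product: 12 ethyl 3-[4-(benzyloxy)-2,5-dimethoxyphenyl]-2-methoxy-3-oxopropanoate
Conditions: DMP (1.2 equiv), CH2Cl2, 0 °C to rt
Reagents that add atoms: none
Why: Dess–Martin oxidation of the secondary benzylic alcohol under neutral conditions avoids retro-aldol cleavage and gives the β-keto ester, whose C2 stereocentre is racemic and labile.

Step 8
Reactants: 4 2,4-dimethoxybenzene-1,3,5-triol; 12 ethyl 3-[4-(benzyloxy)-2,5-dimethoxyphenyl]-2-methoxy-3-oxopropanoate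
Product: 15 2-[4-(benzyloxy)-2,5-dimethoxyphenyl]-5,7-dihydroxy-3,6,8-trimethoxy-4H-chromen-4-one, via aroyl(methoxy)ketene 13 (not isolated), via ortho-hydroxyaryl beta-diketone 14 (not isolated)
Conditions: 4 (1.5 equiv), neat melt, 240 °C, Ar sweep, 15 min
Reagents that add atoms: none
Why: Thermal loss of ethanol from the enol of 12 should give ketene 13 (or, equivalently, the aryl ester followed by acyl shift), which acylates the only ring C–H of 4 (C6, ortho and para to three hydroxyls) to give diketone 14 and so forms C4–C4a; a flanking hydroxyl then adds to the aroyl carbonyl and water is lost, forming O1–C2. The closest known reaction is the Mentzer thermal chromone synthesis from phloroglucinols and aroylacetic esters, in which alpha-substituted keto esters are known to deliver 3-substituted chromones. Ring C closes by 6-exo-trig attack of the phenolic oxygen on the ketone carbon, followed by dehydration to the aromatic pyranone. No stereocentre is formed, and the racemic C2 of 12 becomes the sp2 carbon C3. The step needs chromone rather than coumarin formation: without acid the ketone is not activated for Pechmann-type attack by the ring, the ketene or ester carbon is the acylating site, and the alpha-methoxy group further disfavours the coumarin pathway. Regiochemistry is fixed because 4 has one C–H and two hydroxyls related by its mirror plane, so either closure gives the same flavone and the other hydroxyl becomes the chelated 5-OH; the excess of 4, which can be C-acylated only once, limits O-aroylation of the product.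

Step 9
Reactants: 15 2-[4-(benzyloxy)-2,5-dimethoxyphenyl]-5,7-dihydroxy-3,6,8-trimethoxy-4H-chromen-4-one
Product: 16 5,7-dihydroxy-2-(4-hydroxy-2,5-dimethoxyphenyl)-3,6,8-trimethoxy-4H-chromen-4-one (5,7,4'-trihydroxy-3,6,8,2',5'-pentamethoxyflavone)
Conditions: H2 (1 atm), 10% Pd/C, EtOAc/THF, rt
Reagents that add atoms: none
Why: Hydrogenolysis of the single benzyl aryl ether; the tetrasubstituted C2=C3 bond of the aromatic pyranone, the carbonyl and the methyl ethers should not be reduced under these mild conditions.

**Compound list**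

1 | 1,3,5-tris(benzyloxy)benzene | C(Oc1cc(OCc2ccccc2)cc(OCc2ccccc2)c1)c1ccccc1 | starting material
2 | 1,3,5-tris(benzyloxy)-2,4-dibromobenzene | Brc1c(OCc2ccccc2)cc(OCc2ccccc2)c(Br)c1OCc1ccccc1 | intermediate
3 | 1,3,5-tris(benzyloxy)-2,4-dimethoxybenzene | COc1c(OCc2ccccc2)cc(OCc2ccccc2)c(OC)c1OCc1ccccc1 | intermediate
4 | 2,4-dimethoxybenzene-1,3,5-triol | COc1c(O)cc(O)c(OC)c1O | intermediate
5 | 2,5-dimethoxyphenol | COc1ccc(OC)c(O)c1 | starting material
6 | 2-(benzyloxy)-1,4-dimethoxybenzene | COc1ccc(OC)c(OCc2ccccc2)c1 | intermediate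
7 | N-[4-(benzyloxy)-2,5-dimethoxybenzylidene]-N-methylmethanaminium dichlorophosphate (not isolated) | C[N+](C)=Cc1cc(OC)c(OCc2ccccc2)cc1OC.[O-]P(Cl)(Cl)=O | intermediate
8 | 4-(benzyloxy)-2,5-dimethoxybenzaldehyde | O=Cc1cc(OC)c(OCc2ccccc2)cc1OC | intermediate
9 | ethyl methoxyacetate | CCOC(=O)COC | starting material
10 | lithium 1-ethoxy-2-methoxyethen-1-olate (enolate geometry not specified; not isolated) | [Li+].CCOC([O-])=COC | intermediate
11 | ethyl 3-[4-(benzyloxy)-2,5-dimethoxyphenyl]-3-hydroxy-2-methoxypropanoate (racemic, mixture of syn and anti diastereomers, no configuration assigned) | CCOC(=O)C(OC)C(O)c1cc(OC)c(OCc2ccccc2)cc1OC | intermediate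
12 | ethyl 3-[4-(benzyloxy)-2,5-dimethoxyphenyl]-2-methoxy-3-oxopropanoate (racemic, enolisable) | CCOC(=O)C(OC)C(=O)c1cc(OC)c(OCc2ccccc2)cc1OC | intermediate
13 | 3-[4-(benzyloxy)-2,5-dimethoxyphenyl]-2-methoxy-3-oxoprop-1-en-1-one (aroyl(methoxy)ketene; not isolated) | O=C=C(OC)C(=O)c1cc(OC)c(OCc2ccccc2)cc1OC | intermediate
14 | 1-[4-(benzyloxy)-2,5-dimethoxyphenyl]-2-methoxy-3-(2,4,6-trihydroxy-3,5-dimethoxyphenyl)propane-1,3-dione (racemic, enolisable; not isolated) | COC(C(=O)c1cc(OC)c(OCc2ccccc2)cc1OC)C(=O)c1c(O)c(OC)c(O)c(OC)c1O | intermediate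
15 | 2-[4-(benzyloxy)-2,5-dimethoxyphenyl]-5,7-dihydroxy-3,6,8-trimethoxy-4H-chromen-4-one | COc1c(O)c(OC)c2oc(-c3cc(OC)c(OCc4ccccc4)cc3OC)c(OC)c(=O)c2c1O | intermediate
16 | 5,7-dihydroxy-2-(4-hydroxy-2,5-dimethoxyphenyl)-3,6,8-trimethoxy-4H-chromen-4-one (achiral) | COc1cc(-c2oc3c(OC)c(O)c(OC)c(O)c3c(=O)c2OC)c(OC)cc1O | target

**Step count**

Total step count: 9.
Longest linear sequence: 6 steps (steps 4, 5, 6, 7, 8 and 9, from 2,5-dimethoxyphenol 5). The triol branch (steps 1 to 3) joins at step 8.

**Steps most likely to fail**

Step 8. The melt may break down through thermal or oxidative degradation of the triol. The acylketene may oligomerise, or may O-acylate without the later shift to carbon. The benzyl ether may migrate or cleave at 240 °C. The fallback is an Allan–Robinson flavone synthesis that sets out from 4 and 8 and returns at 15. Triol 4 would be acylated at its only ring C–H under Hoesch conditions (methoxyacetonitrile, ZnCl2, HCl, Et2O, 0 °C) to give 1-(2,4,6-trihydroxy-3,5-dimethoxyphenyl)-2-methoxyethan-1-iminium chloride F1. Hot water should hydrolyse this to 2-methoxy-1-(2,4,6-trihydroxy-3,5-dimethoxyphenyl)ethan-1-one F2. Aldehyde 8 would be oxidised under Pinnick conditions (NaClO2, NaH2PO4, 2-methylbut-2-ene, t-BuOH/H2O) to 4-(benzyloxy)-2,5-dimethoxybenzoic acid F3. Dehydration of F3 with DCC (0.5 equiv, CH2Cl2) should give 4-(benzyloxy)-2,5-dimethoxybenzoic anhydride F4. Heating F2 with F4 and Et3N at 160–170 °C should give the flavone, chiefly as its 7-O-aroyl ester 2-[4-(benzyloxy)-2,5-dimethoxyphenyl]-5-hydroxy-3,6,8-trimethoxy-4-oxo-4H-chromen-7-yl 4-(benzyloxy)-2,5-dimethoxybenzoate F5. Saponification (KOH, aqueous EtOH, reflux) then returns 15.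

Step 2. Each bromine sits between two benzyloxy groups, so substitution may be slow, may stop after one exchange, or may be overtaken by protodebromination. The fallback makes the C–O bonds by oxidation of C–B bonds instead of by substitution at the halide; it sets out from 2 and returns at 3. Bromine–lithium exchange at one bromine (n-BuLi, THF, −78 °C), trapping with B(OMe)3 and oxidation (H2O2, NaOH) should give 2,4,6-tris(benzyloxy)-3-bromophenol F6. O-Methylation (MeI, K2CO3, DMF) should give 1,3,5-tris(benzyloxy)-2-bromo-4-methoxybenzene F7. Repeating the exchange, borylation and oxidation should give 2,4,6-tris(benzyloxy)-3-methoxyphenol F8, and a second methylation returns 3.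

Step 3. The pentaoxygenated triol may oxidise in air during filtration, concentration or storage before it reaches step 8. The fallback isolates a stable surrogate; it sets out from 3 and returns at 4. The hydrogenolysis filtrate would be acetylated directly under argon (Ac2O, pyridine) to 2,4-dimethoxybenzene-1,3,5-triyl triacetate F9, which can be purified and stored. Acid methanolysis in degassed HCl/MeOH followed by evaporation should release 4, with only volatile by-products, immediately before step 8.

**Further compounds**

F1 | step 8 | 1-(2,4,6-trihydroxy-3,5-dimethoxyphenyl)-2-methoxyethan-1-iminium chloride | COCC(=[NH2+])c1c(O)c(OC)c(O)c(OC)c1O.[Cl-]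
F2 | step 8 | 2-methoxy-1-(2,4,6-trihydroxy-3,5-dimethoxyphenyl)ethan-1-one | COCC(=O)c1c(O)c(OC)c(O)c(OC)c1O
F3 | step 8 | 4-(benzyloxy)-2,5-dimethoxybenzoic acid | OC(=O)c1cc(OC)c(OCc2ccccc2)cc1OC
F4 | step 8 | 4-(benzyloxy)-2,5-dimethoxybenzoic anhydride | O=C(OC(=O)c1cc(OC)c(OCc2ccccc2)cc1OC)c1cc(OC)c(OCc2ccccc2)cc1OC
F5 | step 8 | 2-[4-(benzyloxy)-2,5-dimethoxyphenyl]-5-hydroxy-3,6,8-trimethoxy-4-oxo-4H-chromen-7-yl 4-(benzyloxy)-2,5-dimethoxybenzoate | COc1c(OC(=O)c2cc(OC)c(OCc3ccccc3)cc2OC)c(OC)c2oc(-c3cc(OC)c(OCc4ccccc4)cc3OC)c(OC)c(=O)c2c1O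
F6 | step 2 | 2,4,6-tris(benzyloxy)-3-bromophenol | Oc1c(OCc2ccccc2)cc(OCc2ccccc2)c(Br)c1OCc1ccccc1
F7 | step 2 | 1,3,5-tris(benzyloxy)-2-bromo-4-methoxybenzene | COc1c(OCc2ccccc2)cc(OCc2ccccc2)c(Br)c1OCc1ccccc1
F8 | step 2 | 2,4,6-tris(benzyloxy)-3-methoxyphenol | COc1c(OCc2ccccc2)cc(OCc2ccccc2)c(O)c1OCc1ccccc1
F9 | step 3 | 2,4-dimethoxybenzene-1,3,5-triyl triacetate | COc1c(OC(C)=O)cc(OC(C)=O)c(OC)c1OC(C)=O
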